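The readings were computed with made-up constants; scatter was added.

- One unit here is the electrophile charged, and every percent is a share of that unit, with a side product or homo dimer holding two electrophile units.

| flask | electrophile | nucleophile | free base | remark | time |
|---|---|---|---|---|---|
| oak | 0.050 M | 0.090 M | 0.20 M | run made earlier |  |
| flask | 0.050 M | 0.0900 M | 0.100 M |  | 15 d |

oak run (percent of the electrophile charged)

| time / d | target / % |
|---|---|
| 0.417 | 27.8 |
| 0.833 | 31.6 |
| 1.25 | 33.0 |
| 1.67 | 33.4 |
| 2.00 | 33.6 |
| 2.50 | 34.1 |
| 3.00 | 34.3 |

(standard deviation of a reading: 0.5 percentage points)

- percent here means electrophile units held: one side product or homo dimer counts as two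
- what was read earlier has a scatter of 0.5 percentage points, one standard deviation
- what may be going on: electrophile + nucleophile <-> acid set free + target; nucleophile + acid set free <-> protonated nucleophile; acid set free + free base <-> salt of the base; electrophile + target -> side product; 2 electrophile -> homo dimer
- the reaction counts as stopped when no species that holds the electrophile changes by six tenths of a point or more over the second half of the time
- no earlier run changes the charge of free base; that part of a forecast is a guess

* why nothing more happens at 15 d, or that something still does (it is still moving / all of the electrophile has reacted / the free base has run out first / the nucleophile has run out first / forward and back rates have come level)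
* amount of target at 15 d, in percent of the electrophile charged

- First ledger entry: the last oak reading puts 34.3% of the unit in target. If target, side product and homo dimer hold the whole unit at the end, the last two share the remainder, which, as a reading, is 1.92 units lost per unit kept.
- Electrophile should be the limiting reagent, since the flask holds 1.80 units of nucleophile and 2.00 of free base per unit. The effect of this free base charge remains a guess.
- Each loss step pairs electrophile with electrophile or target, both scaling with the electrophile charge, while the target step pairs it with nucleophile. The falling curves are replaced by one mean ratio: units lost per unit kept, multiplied by nucleophile per electrophile charged, read 3.45 in the oak run, and this is the loss number.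
- The flask has the oak ratio of electrophile to nucleophile, so this reckoning, which has no term for free base, closes the books with 34.3% in target.
- The forecast is lower than this reckoning, with 33.5% and the verdict all of the electrophile has reacted: “So the electrophile is gone within days, mostly as dimer”.
- The flask gives 33.3%, and its verdict is all of the electrophile has reacted.

    electrophile + nucleophile ⇌ acid set free + target (K = 5.80, k = 2.61 × 10⁻⁴ M⁻¹ s⁻¹)
    nucleophile + acid set free ⇌ protonated nucleophile, settled at all times (K = 38000 M⁻¹)
    acid set free + free base ⇌ salt of the base, settled at all times (K = 2900 M⁻¹)
    electrophile + target → side product (k = 4.71 × 10⁻⁴ M⁻¹ s⁻¹)
    2 electrophile → homo dimer (k = 3.46 × 10⁻⁴ M⁻¹ s⁻¹)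

- At 15.0 d the flask's books read electrophile 0%, target 33.3%, side product 27.3% and homo dimer 39.4%. Its own loss number is 3.60, and the undoing of acid set free + target makes no difference to the target. The neighbour flask, the same flask but with 0.030 M of electrophile, has 3.00 equiv of nucleophile, and the oak loss number gives it 46.5% in target. At 15.0 d that neighbour flask holds electrophile 0%, side product 24.4%, homo dimer 28.8% and target 46.8%.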